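**Retrosynthetic overview**
1. Target 12 ⇐ hispidulin 11 by selective O-sulfation of the 7- and 4'-OH; the chelated 5-OH stays free.
2. 11 ⇐ tribenzyl ether 10 by global hydrogenolysis.
3. Key disconnection C2–C1': 10 ⇐ chromone 7 + aryl iodide 8. The normally electrophilic enone β-carbon C2 is turned into a zinc nucleophile (β-acylvinyl anion, homoenolate-type d3 synthon) and joined to the electrophilic C–I carbon.
4. 7 ⇐ acetophenone 5 + one carbon from DMF-DMA; 5 ⇐ phloroacetophenone 1 by dibenzylation, Elbs para-hydroxylation and selective O-methylation.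
5. Ring order: A ring bought (1), C ring (pyranone) closed in step 4, B ring attached in step 5.

Assumption: the target has no stereocentre, so no configuration has to be set; the sulfates are taken in the hydrogen sulfate form drawn, released from the salt by cold H+ exchange.

**Step 1**
Reactants: 1 2',4',6'-trihydroxyacetophenone
Product: 2 1-[2,4-bis(benzyloxy)-6-hydroxyphenyl]ethanone
Conditions: BnBr (2.1 equiv), K2CO3 (2.2 equiv), DMF, rt→60 °C
Reagents that add atoms: benzyl bromide, BrCc1ccccc1
Why: Williamson etherification; the OH hydrogen-bonded to the acetyl carbonyl is the least nucleophilic, so two equivalents of BnBr alkylate the 4-OH and one ortho-OH and leave the chelated OH free.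

**Step 2**
Reactants: 2 1-[2,4-bis(benzyloxy)-6-hydroxyphenyl]ethanone
Product: 4 1-[2,4-bis(benzyloxy)-3,6-dihydroxyphenyl]ethanone, via aryl sulfate potassium salt 3 (not isolated)
Conditions: K2S2O8, aq KOH, pyridine, 10 °C→rt, 24 h; then HCl (pH 1), Na2SO3, 85 °C, 30 min
Reagents that add atoms: potassium persulfate, [K+].[K+].[O-]S(=O)(=O)OOS(=O)(=O)[O-]
Why: Elbs persulfate oxidation; the phenoxide attacks the peroxide oxygen through its only free para carbon (C3, between the two OBn groups), and dilute acid hydrolyses the aryl sulfate 3 to the hydroquinone without touching the benzyl ethers.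

**Step 3**
Reactants: 4 1-[2,4-bis(benzyloxy)-3,6-dihydroxyphenyl]ethanone
Product: 5 1-[2,4-bis(benzyloxy)-6-hydroxy-3-methoxyphenyl]ethanone
Conditions: MeI (1.1 equiv), K2CO3 (1.2 equiv), acetone, reflux, N2
Reagents that add atoms: iodomethane, CI
Why: Williamson O-methylation; the 6-OH is locked in a hydrogen bond to the ketone, so one equivalent of MeI methylates only the free 3-OH (classical selective methylation of quinacetophenones).

**Step 4**
Reactants: 5 1-[2,4-bis(benzyloxy)-6-hydroxy-3-methoxyphenyl]ethanone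
Product: 7 5,7-bis(benzyloxy)-6-methoxy-4H-chromen-4-one, via enaminone 6 (not isolated)
Conditions: DMF-DMA (3 equiv), toluene, 100 °C; evaporate; AcOH, 90 °C, 1 h
Reagents that add atoms: N,N-dimethylformamide dimethyl acetal, COC(OC)N(C)C
Why: Enaminone condensation of the methyl ketone with DMF-DMA, then acid-promoted intramolecular oxa-Michael addition–elimination (loss of Me2NH) closes the chromone; AcOH is too weak to cleave the benzyl ethers.

**Step 5**
Reactants: 7 5,7-bis(benzyloxy)-6-methoxy-4H-chromen-4-one; 8 1-(benzyloxy)-4-iodobenzene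
Product: 10 5,7-bis(benzyloxy)-2-[4-(benzyloxy)phenyl]-6-methoxy-4H-chromen-4-one, via bis(chromon-2-yl)zinc 9 (not isolated)
Conditions: TMP2Zn·2MgCl2·2LiCl (0.6 equiv), THF, −30 °C, 1 h; then 8 (1.0 equiv), Pd(dba)2 (3 mol %), P(2-furyl)3 (6 mol %), 25→50 °C
Reagents that add atoms: none
Why: Lewis-acid-triggered C–H zincation followed by Negishi cross-coupling; MgCl2 bound to the C4 carbonyl (chelated by the 5-OBn) steers the TMP-zinc base to C2–H, so the normally electrophilic enone β-carbon becomes a β-acylvinyl zinc nucleophile that Pd(0) couples with the C–I carbon of 8, following the known C2 zincation/arylation of chromones.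

**Step 6**
Reactants: 10 5,7-bis(benzyloxy)-2-[4-(benzyloxy)phenyl]-6-methoxy-4H-chromen-4-one
Product: 11 hispidulin (5,7-dihydroxy-2-(4-hydroxyphenyl)-6-methoxy-4H-chromen-4-one)
Conditions: H2 (1 atm), 10 % Pd/C, THF/MeOH 1:1, rt
Reagents that add atoms: none
Why: Catalytic hydrogenolysis of the three benzylic C–O bonds is much faster than reduction of the chromone C2=C3 bond, so the flavone core and the methyl ether survive.

**Step 7**
Reactants: 11 hispidulin
Product: 12 hispidulin 7,4'-disulfate
Conditions: SO3·pyridine (6 equiv), pyridine, 45 °C, 12 h; MeOH quench; Sephadex LH-20; Dowex 50WX8 (H+), 0 °C, lyophilise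
Reagents that add atoms: sulfur trioxide pyridine complex, O=S(=O)([O-])[n+]1ccccc1
Why: O-sulfonation with an SO3–amine complex; the acidic, unhindered 7- and 4'-OH react, while the 5-OH is deactivated by its hydrogen bond to C4=O and flanked by the OMe, so the 7,4'-disulfate forms selectively.

**Compound list**
1 | 2',4',6'-trihydroxyacetophenone | CC(=O)c1c(O)cc(O)cc1O | starting material
2 | 1-[2,4-bis(benzyloxy)-6-hydroxyphenyl]ethanone | CC(=O)c1c(O)cc(OCc2ccccc2)cc1OCc1ccccc1 | intermediate
3 | potassium 3-acetyl-2,6-bis(benzyloxy)-4-hydroxyphenyl sulfate | CC(=O)c1c(O)cc(OCc2ccccc2)c(OS(=O)(=O)[O-])c1OCc1ccccc1.[K+] | intermediate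
4 | 1-[2,4-bis(benzyloxy)-3,6-dihydroxyphenyl]ethanone | CC(=O)c1c(O)cc(OCc2ccccc2)c(O)c1OCc1ccccc1 | intermediate
5 | 1-[2,4-bis(benzyloxy)-6-hydroxy-3-methoxyphenyl]ethanone | CC(=O)c1c(O)cc(OCc2ccccc2)c(OC)c1OCc1ccccc1 | intermediate
6 | (E)-1-[2,4-bis(benzyloxy)-6-hydroxy-3-methoxyphenyl]-3-(dimethylamino)prop-2-en-1-one | CN(C)/C=C/C(=O)c1c(O)cc(OCc2ccccc2)c(OC)c1OCc1ccccc1 | intermediate
7 | 5,7-bis(benzyloxy)-6-methoxy-4H-chromen-4-one | COc1c(OCc2ccccc2)cc2occc(=O)c2c1OCc1ccccc1 | intermediate
8 | 1-(benzyloxy)-4-iodobenzene | Ic1ccc(OCc2ccccc2)cc1 | starting material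
9 | bis[5,7-bis(benzyloxy)-6-methoxy-4-oxo-4H-chromen-2-yl]zinc | COc1c(OCc2ccccc2)cc2oc([Zn]c3cc(=O)c4c(OCc5ccccc5)c(OC)c(OCc5ccccc5)cc4o3)cc(=O)c2c1OCc1ccccc1 | intermediate
10 | 5,7-bis(benzyloxy)-2-[4-(benzyloxy)phenyl]-6-methoxy-4H-chromen-4-one | COc1c(OCc2ccccc2)cc2oc(-c3ccc(OCc4ccccc4)cc3)cc(=O)c2c1OCc1ccccc1 | intermediate
11 | hispidulin, 5,7-dihydroxy-2-(4-hydroxyphenyl)-6-methoxy-4H-chromen-4-one | COc1c(O)cc2oc(-c3ccc(O)cc3)cc(=O)c2c1O | intermediate
12 | hispidulin 7,4'-disulfate | COc1c(OS(=O)(=O)O)cc2oc(-c3ccc(OS(=O)(=O)O)cc3)cc(=O)c2c1O | target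

**Totals**
Total step count: 7. Longest linear sequence: 7 steps (1 → 12; 8 enters at step 5).

**Steps most likely to fail**

Step 2 (Elbs oxidation): the para position is crowded by two OBn groups and Elbs yields are usually only 30–40 %, with much recovered 2. The fallback sets out from 2 and changes the oxidation to a two-electron para-oxidation followed by reduction. Teuber oxidation with Fremy's salt (ON(SO3K)2, KH2PO4 buffer, acetone/H2O, rt) gives the para-quinone 2-acetyl-3,5-bis(benzyloxy)cyclohexa-2,5-diene-1,4-dione F1. Shaking F1 with aqueous Na2S2O4/EtOAc reduces it to the hydroquinone, which is 4, where the route is rejoined.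

Step 5 (C2 zincation/Negishi coupling): the 5-OBn/C4=O chelate could divert metalation to C3, or the zinc species could couple sluggishly. The fallback sets out from 7 and attaches the aryl group with normal polarity. Pd(TFA)2/2,2'-bipyridine-catalysed conjugate addition of 4-(benzyloxy)phenylboronic acid to C2 gives racemic 5,7-bis(benzyloxy)-2-[4-(benzyloxy)phenyl]-6-methoxychroman-4-one F2. Dehydrogenation of F2 with DDQ (dioxane, 100 °C) or I2/DMSO removes the stereocentre and gives 10.

Step 7 (sulfation): risks are incomplete or excess sulfation and loss of the acid-labile aryl hydrogen sulfates during isolation. The fallback sets out from 11 and uses protected sulfate diesters. 2,2,2-Trichloroethyl chlorosulfate (2.2 equiv), Et3N and DMAP in THF at 0 °C give the neutral, silica-stable 5-hydroxy-6-methoxy-4-oxo-2-{4-[(2,2,2-trichloroethoxy)sulfonyloxy]phenyl}-4H-chromen-7-yl 2,2,2-trichloroethyl sulfate F3. Zn dust/HCO2NH4 in MeOH at rt cleaves both trichloroethyl groups, and cold H+ exchange gives 12.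

**Further compounds**
F1 | step 2 | 2-acetyl-3,5-bis(benzyloxy)cyclohexa-2,5-diene-1,4-dione | CC(=O)C1=C(OCc2ccccc2)C(=O)C(OCc2ccccc2)=CC1=O
F2 | step 5 | racemic 5,7-bis(benzyloxy)-2-[4-(benzyloxy)phenyl]-6-methoxychroman-4-one | COc1c(OCc2ccccc2)cc2c(c1OCc1ccccc1)C(=O)CC(c1ccc(OCc3ccccc3)cc1)O2
F3 | step 7 | 5-hydroxy-6-methoxy-4-oxo-2-{4-[(2,2,2-trichloroethoxy)sulfonyloxy]phenyl}-4H-chromen-7-yl 2,2,2-trichloroethyl sulfate | COc1c(OS(=O)(=O)OCC(Cl)(Cl)Cl)cc2oc(-c3ccc(OS(=O)(=O)OCC(Cl)(Cl)Cl)cc3)cc(=O)c2c1O
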